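**Strategy.** Ring A (the carbocycle C4a–C5–C6–C7–C8–C8a, chromene numbering) is not assembled as a six-membered ring: it grows from the four-membered ring of cyclobutenone 12 by insertion of the two alkyne carbons of siloxyalkyne 6. This thermal cascade (4π opening, [2+2], 4π opening, 6π closure) exploits the alternating pattern of ring A, oxygen on C5, C7, C8a and carbon on C6, C8, C4a. In one operation it should deliver a phenol carrying the lavandulyl group, the benzylic stereocentre and three differentiated oxygens. Ring B is then annulated through a Mitsunobu inversion and an acylation, and C8 is made quaternary by catalyst-controlled dearomative prenylation.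

Key step: step 5

Remarks on the chemistry:
- Atoms are numbered as in 2H-chromene (O1, C2, C3, C4, C4a, C5 to C8, C8a); ring A is the carbocycle, ring B the pyranone.
- Lav = (2S)-5-methyl-2-(prop-1-en-2-yl)hex-4-en-1-yl, the lavandulyl group with the spatial arrangement of (R)-lavandulol. The descriptor reads S once C1 of the group is bonded to carbon.
- (R)-Lavandulol is taken as commercially available.
- The sense of induction of the organocatalyst in step 3 is assumed; the pseudo-enantiomeric catalyst gives the opposite sense. For the phosphine ligand in step 11 the sense is not assigned in advance.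

Step 1
Reactants: 1 (R)-lavandulol
Product: 3 trimethyl[(4S)-7-methyl-4-(prop-1-en-2-yl)oct-6-en-1-yn-1-yl]silane, via lavandulyl triflate 2 (not isolated)
Conditions: Tf2O, 2,6-lutidine, CH2Cl2, −78 °C; then LiC≡CSiMe3 (from Me3SiC≡CH, n-BuLi), THF–DMPU, −78 to −20 °C
Reagents that add atoms: trimethylsilylacetylene (used as its lithium salt), C#C[Si](C)(C)C
Why: Low-temperature SN2 displacement of a primary triflate by a lithium acetylide is a standard chain extension of β-branched alcohols and should outrun elimination; the stereocentre is not involved and keeps its spatial arrangement.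

Step 2
Reactants: 3 trimethylsilyl alkyne
Product: 6 triisopropyl{[(4S)-7-methyl-4-(prop-1-en-2-yl)oct-6-en-1-yn-1-yl]oxy}silane, via lithium acetylide 4 (not isolated), via lithium ynolate 5 (not isolated)
Conditions: MeLi·LiBr, THF, 0 °C to rt; t-BuOOLi (from t-BuOOH, LiN(SiMe3)2), THF, −78 to 0 °C; i-Pr3SiOTf, −78 °C
Reagents that add atoms: lithium tert-butyl peroxide (one oxygen atom), CC(C)(C)OO[Li]; triisopropylsilyl trifluoromethanesulfonate, CC(C)[Si](OS(=O)(=O)C(F)(F)F)(C(C)C)C(C)C
Why: Methyllithium cleaves the C(sp)–Si bond to acetylide 4, oxygen transfer from the lithium peroxide converts 4 into ynolate 5, and the bulky silyl triflate traps 5 on oxygen, which is the established preparation of siloxyalkynes.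

Step 3
Reactants: 7 3-phenylglutaric anhydride
Product: 8 (3S)-5-methoxy-5-oxo-3-phenylpentanoic acid
Conditions: MeOH (10 equiv), quinidine-derived bifunctional 3,5-bis(trifluoromethyl)benzenesulfonamide organocatalyst (10 mol%), MTBE, 0 °C
Reagents that add atoms: methanol, CO
Why: Organocatalytic enantioselective methanolysis (desymmetrisation) of a prochiral cyclic anhydride, in which the catalyst activates methanol by general-base catalysis and one enantiotopic carbonyl group by hydrogen bonding, sets the future benzylic stereocentre.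

Step 4
Reactants: 8 hemiester; 9 ethoxyacetylene
Product: 12 methyl (3R)-3-(2-ethoxy-4-oxocyclobut-2-en-1-yl)-3-phenylpropanoate, via acid chloride 10 (not isolated), via ketene 11 (not isolated)
Conditions: (COCl)2, DMF (cat.), CH2Cl2, 0 °C to rt; evaporate; then slow addition to 9 (3 equiv), Et3N, Et2O, 0 °C to rt
Reagents that add atoms: none
Why: Dehydrochlorination of 10 gives aldoketene 11, which is trapped by the electron-rich alkyne in a regioselective [2+2] cycloaddition (ketene carbonyl carbon to the unsubstituted alkyne carbon), the classical entry to 3-ethoxycyclobutenones; the benzylic centre is β to the ketene and cannot epimerise, and the new ring stereocentre is lost again in step 5.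

Step 5
Reactants: 12 cyclobutenone; 6 siloxyalkyne (1.3 equiv)
Product: 17 methyl (3S)-3-{6-ethoxy-2-hydroxy-3-Lav-4-[(triisopropylsilyl)oxy]phenyl}-3-phenylpropanoate, via vinylketene 13 (not isolated), via alkenylcyclobutenone 14 (not isolated), via dienylketene 15 (not isolated), via cyclohexadienone 16 (not isolated)
Conditions: toluene, 90–110 °C, sealed tube
Reagents that add atoms: none
Why: Danheiser benzannulation: heating opens 12 by 4π-electrocyclic ring opening to vinylketene 13, which adds siloxyalkyne 6 in a regioselective [2+2] cycloaddition (ketene carbonyl carbon to the lavandulyl-bearing, nucleophilic alkyne carbon) to give 4-alkenylcyclobutenone 14; a second 4π opening gives dienylketene 15, whose 6π-electrocyclisation gives cyclohexadienone 16, and enolisation gives phenol 17. The closest known reaction type is the thermal annulation of cyclobutenones, 3-alkoxy ones included, with alkoxy- and siloxyalkynes to resorcinol and phloroglucinol derivatives. The only ring closed is ring A, by a thermally allowed disrotatory 6π-electrocyclisation, in which the four carbons of the four-membered ring (they become C7, C6, C5 and C4a) are joined through the two alkyne carbons (C8 and C8a). No stereocentre is created: the ring stereocentre of 12 becomes sp2, and the benzylic and lavandulyl centres lie outside the reacting π-system and are retained. The step needs regiocontrol in the [2+2] event, which the polarisation of ketene and ynol ether secures, so that OH (C7), OSi (C8a) and OEt (C5) come out differentiated with lavandulyl on C8 and the side chain on C6.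

Step 6
Reactants: 17 silyl ether
Product: 18 methyl (3S)-3-(6-ethoxy-2,4-dihydroxy-3-Lav-phenyl)-3-phenylpropanoate
Conditions: Bu4NF, AcOH, THF, 0 °C
Reagents that add atoms: none
Why: Fluoride cleaves the aryl silyl ether, driven by the Si–F bond, and acetic acid buffers the phenoxide so that the methyl ester is left alone.

Step 7
Reactants: 19 tert-butyl (3S)-3-hydroxybutanoate
Product: 20 tert-butyl (2S,3S)-3-hydroxy-2-methylbutanoate
Conditions: LiN(i-Pr)2 (2.2 equiv), THF, −50 to −20 °C; MeI, DMPU, −78 to 0 °C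
Reagents that add atoms: iodomethane, CI
Why: Fráter–Seebach alkylation: the chelated lithium alkoxide enolate is methylated on the face opposite to the C3 methyl group, which should give the anti (2S,3S) product.

Step 8
Reactants: 18 diphenol; 20 hydroxy ester
Product: 21 tert-butyl (2S,3R)-3-{5-ethoxy-3-hydroxy-4-[(1S)-3-methoxy-3-oxo-1-phenylpropyl]-2-Lav-phenoxy}-2-methylbutanoate
Conditions: PPh3, DIAD, toluene, 0 °C to rt
Reagents that add atoms: none
Why: Mitsunobu etherification proceeds by SN2 attack of the phenol on the alkoxyphosphonium ion with inversion, which turns the (3S)-carbinol into the (R)-configured C2–O1 bond of ring B; the phenol with a single ortho substituent should react, the other being shielded by two branched ortho groups.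

Step 9
Reactants: 21 tert-butyl ester
Product: 23 (2S,3R)-3-{5-ethoxy-3-hydroxy-4-[(1S)-3-methoxy-3-oxo-1-phenylpropyl]-2-Lav-phenoxy}-2-methylbutanoic acid, via bis(trimethylsilyl) derivative 22 (not isolated)
Conditions: Me3SiOTf, 2,6-lutidine, CH2Cl2, 0 °C; then aqueous pH 4 buffer, MeOH
Reagents that add atoms: none
Why: The silyl triflate activates the tert-butyl ester, which loses 2-methylpropene to give the silyl ester (the phenol is silylated at the same time), and aqueous work-up frees acid and phenol; the buffered reagent should leave the methyl ester, the alkenes and the stereocentres untouched.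

Step 10
Reactants: 23 aryloxy acid
Product: 25 methyl (3S)-3-[(2R,3S)-5-ethoxy-7-hydroxy-2,3-dimethyl-8-Lav-4-oxo-3,4-dihydro-2H-chromen-6-yl]-3-phenylpropanoate, via mixed anhydride 24 (not isolated)
Conditions: (CF3CO)2O, CH2Cl2, 0 °C; then NaHCO3, MeOH, 0 °C
Reagents that add atoms: none
Why: Intramolecular Friedel–Crafts acylation through the mixed trifluoroacetic anhydride closes the six-membered ring B at C4a, the only unsubstituted position of the electron-rich ring and ortho to the ether oxygen; no base is present, so the cis (2R,3S) arrangement should be kept.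

Step 11
Reactants: 25 chromanone phenol
Product: 26 methyl (3S)-3-[(2R,3S,8S)-5-ethoxy-2,3-dimethyl-8-(3-methylbut-2-en-1-yl)-8-Lav-4,7-dioxo-3,4,7,8-tetrahydro-2H-chromen-6-yl]-3-phenylpropanoate
Conditions: Pd2(dba)3·CHCl3 (2.5 mol%), trans-N,N'-(cyclohexane-1,2-diyl)bis[2-(diphenylphosphanyl)benzamide] (7.5 mol%, the enantiomer that delivers the required C8 configuration), prenyl acetate, Cs2CO3, toluene, 0 °C to rt
Reagents that add atoms: 3-methylbut-2-en-1-yl acetate, CC(C)=CCOC(C)=O
Why: Palladium-catalysed asymmetric allylic alkylation with dearomatisation: the caesium phenoxide attacks the π-prenyl complex of divalent palladium through C8 at the unsubstituted allyl terminus (O-allylation is reversible under the catalysis and C6 is shielded by its branched substituent), and the C2-symmetric ligand selects the face of C8, which should set the (8S) quaternary centre under catalyst control.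

Step 12
Reactants: 26 dearomatised diester
Product: 27 target acid
Conditions: LiOH, THF/MeOH/H2O, 0 °C to rt; then 1 M HCl to pH 3
Reagents that add atoms: lithium hydroxide (hydroxide oxygen), [Li+].[OH-]
Why: Hydroxide saponifies the methyl ester and cleaves the vinylogous ethyl ester at C5 by conjugate addition–elimination; the delocalised triketone anion that results protects C3 against epimerisation, and acidification should give the chelated enol acid.

**Compound list**

1 | (R)-lavandulol, (2R)-5-methyl-2-(prop-1-en-2-yl)hex-4-en-1-ol | C=C(C)[C@@H](CC=C(C)C)CO | starting material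
2 | (2R)-5-methyl-2-(prop-1-en-2-yl)hex-4-en-1-yl trifluoromethanesulfonate | C=C(C)[C@@H](CC=C(C)C)COS(=O)(=O)C(F)(F)F | intermediate
3 | trimethyl[(4S)-7-methyl-4-(prop-1-en-2-yl)oct-6-en-1-yn-1-yl]silane | C=C(C)[C@@H](CC=C(C)C)CC#C[Si](C)(C)C | intermediate
4 | lithium (4S)-7-methyl-4-(prop-1-en-2-yl)oct-6-en-1-yn-1-ide | C=C(C)[C@@H](CC=C(C)C)CC#C[Li] | intermediate
5 | lithium (4S)-7-methyl-4-(prop-1-en-2-yl)oct-6-en-1-yn-1-olate (ynolate) | C=C(C)[C@@H](CC=C(C)C)CC#CO[Li] | intermediate
6 | triisopropyl{[(4S)-7-methyl-4-(prop-1-en-2-yl)oct-6-en-1-yn-1-yl]oxy}silane | C=C(C)[C@@H](CC=C(C)C)CC#CO[Si](C(C)C)(C(C)C)C(C)C | intermediate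
7 | 3-phenylglutaric anhydride (4-phenyloxane-2,6-dione) | O=C1CC(c2ccccc2)CC(=O)O1 | starting material
8 | (3S)-5-methoxy-5-oxo-3-phenylpentanoic acid | COC(=O)C[C@@H](c1ccccc1)CC(=O)O | intermediate
9 | ethoxyacetylene (ethoxyethyne) | C#COCC | starting material
10 | methyl (3R)-5-chloro-5-oxo-3-phenylpentanoate | COC(=O)C[C@@H](c1ccccc1)CC(=O)Cl | intermediate
11 | methyl (3R)-5-oxo-3-phenylpent-4-enoate (ketene) | COC(=O)C[C@@H](c1ccccc1)C=C=O | intermediate
12 | methyl (3R)-3-(2-ethoxy-4-oxocyclobut-2-en-1-yl)-3-phenylpropanoate, both epimers at ring C1 | COC(=O)C[C@@H](c1ccccc1)C1C(=O)C=C1OCC | intermediate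
13 | methyl (3R)-5-ethoxy-7-oxo-3-phenylhepta-4,6-dienoate (vinylketene) | COC(=O)C[C@@H](c1ccccc1)C=C(OCC)C=C=O | intermediate
14 | methyl (3R)-5-ethoxy-5-{3-Lav-4-oxo-2-[(triisopropylsilyl)oxy]cyclobut-2-en-1-yl}-3-phenylpent-4-enoate | COC(=O)C[C@@H](c1ccccc1)C=C(OCC)C1C(=O)C(C[C@H](CC=C(C)C)C(C)=C)=C1O[Si](C(C)C)(C(C)C)C(C)C | intermediate
15 | methyl (3R)-5-ethoxy-8-Lav-9-oxo-3-phenyl-7-[(triisopropylsilyl)oxy]nona-4,6,8-trienoate (dienylketene) | COC(=O)C[C@@H](c1ccccc1)C=C(OCC)C=C(O[Si](C(C)C)(C(C)C)C(C)C)C(C[C@H](CC=C(C)C)C(C)=C)=C=O | intermediate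
16 | methyl (3R)-3-{2-ethoxy-5-Lav-6-oxo-4-[(triisopropylsilyl)oxy]cyclohexa-2,4-dien-1-yl}-3-phenylpropanoate | COC(=O)C[C@@H](c1ccccc1)C1C(=O)C(C[C@H](CC=C(C)C)C(C)=C)=C(O[Si](C(C)C)(C(C)C)C(C)C)C=C1OCC | intermediate
17 | methyl (3S)-3-{6-ethoxy-2-hydroxy-3-[(2S)-5-methyl-2-(prop-1-en-2-yl)hex-4-en-1-yl]-4-[(triisopropylsilyl)oxy]phenyl}-3-phenylpropanoate | COC(=O)C[C@@H](c1ccccc1)c1c(O)c(C[C@H](CC=C(C)C)C(C)=C)c(O[Si](C(C)C)(C(C)C)C(C)C)cc1OCC | intermediate
18 | methyl (3S)-3-{6-ethoxy-2,4-dihydroxy-3-[(2S)-5-methyl-2-(prop-1-en-2-yl)hex-4-en-1-yl]phenyl}-3-phenylpropanoate | COC(=O)C[C@@H](c1ccccc1)c1c(O)c(C[C@H](CC=C(C)C)C(C)=C)c(O)cc1OCC | intermediate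
19 | tert-butyl (3S)-3-hydroxybutanoate | C[C@H](O)CC(=O)OC(C)(C)C | starting material
20 | tert-butyl (2S,3S)-3-hydroxy-2-methylbutanoate | C[C@H](O)[C@H](C)C(=O)OC(C)(C)C | intermediate
21 | tert-butyl (2S,3R)-3-{5-ethoxy-3-hydroxy-4-[(1S)-3-methoxy-3-oxo-1-phenylpropyl]-2-[(2S)-5-methyl-2-(prop-1-en-2-yl)hex-4-en-1-yl]phenoxy}-2-methylbutanoate | COC(=O)C[C@@H](c1ccccc1)c1c(O)c(C[C@H](CC=C(C)C)C(C)=C)c(O[C@H](C)[C@H](C)C(=O)OC(C)(C)C)cc1OCC | intermediate
22 | trimethylsilyl (2S,3R)-3-{5-ethoxy-4-[(1S)-3-methoxy-3-oxo-1-phenylpropyl]-2-Lav-3-[(trimethylsilyl)oxy]phenoxy}-2-methylbutanoate | COC(=O)C[C@@H](c1ccccc1)c1c(O[Si](C)(C)C)c(C[C@H](CC=C(C)C)C(C)=C)c(O[C@H](C)[C@H](C)C(=O)O[Si](C)(C)C)cc1OCC | intermediate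
23 | (2S,3R)-3-{5-ethoxy-3-hydroxy-4-[(1S)-3-methoxy-3-oxo-1-phenylpropyl]-2-[(2S)-5-methyl-2-(prop-1-en-2-yl)hex-4-en-1-yl]phenoxy}-2-methylbutanoic acid | COC(=O)C[C@@H](c1ccccc1)c1c(O)c(C[C@H](CC=C(C)C)C(C)=C)c(O[C@H](C)[C@H](C)C(=O)O)cc1OCC | intermediate
24 | mixed anhydride of acid 23 with trifluoroacetic acid | COC(=O)C[C@@H](c1ccccc1)c1c(O)c(C[C@H](CC=C(C)C)C(C)=C)c(O[C@H](C)[C@H](C)C(=O)OC(=O)C(F)(F)F)cc1OCC | intermediate
25 | methyl (3S)-3-{(2R,3S)-5-ethoxy-7-hydroxy-2,3-dimethyl-8-[(2S)-5-methyl-2-(prop-1-en-2-yl)hex-4-en-1-yl]-4-oxo-3,4-dihydro-2H-chromen-6-yl}-3-phenylpropanoate | C=C(C)[C@@H](CC=C(C)C)Cc1c(O)c([C@@H](CC(=O)OC)c3ccccc3)c(OCC)c2c1O[C@H](C)[C@H](C)C2=O | intermediate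
26 | methyl (3S)-3-{(2R,3S,8S)-5-ethoxy-2,3-dimethyl-8-(3-methylbut-2-en-1-yl)-8-[(2S)-5-methyl-2-(prop-1-en-2-yl)hex-4-en-1-yl]-4,7-dioxo-3,4,7,8-tetrahydro-2H-chromen-6-yl}-3-phenylpropanoate | C=C(C)[C@@H](CC=C(C)C)C[C@]1(CC=C(C)C)C(=O)C([C@@H](CC(=O)OC)c3ccccc3)=C(OCC)C2=C1O[C@H](C)[C@H](C)C2=O | intermediate
27 | (3S)-3-{(2R,3S,8S)-5-hydroxy-2,3-dimethyl-8-(3-methylbut-2-en-1-yl)-8-[(2S)-5-methyl-2-(prop-1-en-2-yl)hex-4-en-1-yl]-4,7-dioxo-3,4,7,8-tetrahydro-2H-chromen-6-yl}-3-phenylpropanoic acid | C=C(C)[C@@H](CC=C(C)C)C[C@]1(CC=C(C)C)C(=O)C([C@@H](CC(=O)O)c2ccccc2)=C(O)C2=C1O[C@H](C)[C@H](C)C2=O | target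

**Step count.** Total: 12 steps. Longest linear sequence: 9 steps (steps 1, 2, 5, 6, 8, 9, 10, 11, 12 from (R)-lavandulol; equally steps 3, 4, 5, 6, 8 to 12 from anhydride 7).

**Steps most likely to fail**

Step 11. O-allylation or attack through C6 may compete with allylation at C8, and the chiral ligand may discriminate the two faces of C8 poorly against the bias of the four existing stereocentres. The fallback replaces the ionic delivery of the prenyl group by a sigmatropic one and sets out from 25. Copper-catalysed O-alkylation with 3-chloro-3-methylbut-1-yne (CuCl2 cat., DBU, MeCN, 0 °C) should give the aryl 1,1-dimethylpropargyl ether F1. Semihydrogenation (H2, Pd on CaCO3 poisoned with Pb(OAc)2, quinoline) should give the aryl 1,1-dimethylallyl ether F2. Heating (toluene, 110 °C) should bring about a dearomatising ortho-Claisen rearrangement that delivers the prenyl group to C8; the shift to the more hindered C6 is reversible. The fallback comes back to the route at 26, the C8 epimer being removed by chromatography.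

Step 8. The activated β-hydroxy ester may eliminate to the tiglate, substitution at a branched secondary carbon by a hindered phenol may be slow, and the second phenol may compete. The fallback forms the C–C bond first and closes ring B by an intramolecular Mitsunobu reaction; it sets out from 18 and 20. Ester 20 is cleaved with CF3CO2H in CH2Cl2 to (2S,3S)-3-hydroxy-2-methylbutanoic acid F3. Acylation of 18 with F3 and (CF3CO)2O (CH2Cl2, 0 °C; the hydroxyl is masked in situ as its trifluoroacetate and released with NaHCO3/MeOH) should occur at the only free ring position and give the β-hydroxy ketone F4. Treatment with PPh3 and DIAD in THF should then close ring B with inversion at the carbinol carbon, because only the hydroxyl ortho to the ketone can reach it. The fallback comes back at 25; steps 9 and 10 are then not needed.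

Step 5. The substituent on the sp3 carbon of 12 may slow the cascade (inward rotation in the ring opening, 1,5-hydrogen shift of the vinylketene), or the phenol formed may be acylated by vinylketene that has not yet reacted. The fallback attaches the side chain after the ring expansion and sets out from 6 and commercially available 3-ethoxycyclobut-2-en-1-one. The same thermal ring expansion (toluene, 90 °C) should give the phenol F5. Organocatalytic Friedel–Crafts alkylation and hemiacetalisation with cinnamaldehyde ((S)-α,α-diphenylprolinol trimethylsilyl ether, PhCO2H, toluene) should give the lactol F6; the arene attacks the iminium face anti to the bulky group, which should give the (S) benzylic centre ortho to the free hydroxyl. Oxidation (TEMPO cat., PhI(OAc)2, CH2Cl2) should give the lactone F7. Methanolysis (NaOMe, MeOH, −20 °C, then AcOH) comes back to the route at 17; steps 3 and 4 are then not needed.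

Further compounds
F1 | step 11 | methyl (3S)-3-{(2R,3S)-5-ethoxy-2,3-dimethyl-7-[(2-methylbut-3-yn-2-yl)oxy]-8-[(2S)-5-methyl-2-(prop-1-en-2-yl)hex-4-en-1-yl]-4-oxo-3,4-dihydro-2H-chromen-6-yl}-3-phenylpropanoate | C=C(C)[C@@H](CC=C(C)C)Cc1c(OC(C)(C)C#C)c([C@@H](CC(=O)OC)c3ccccc3)c(OCC)c2c1O[C@H](C)[C@H](C)C2=O
F2 | step 11 | methyl (3S)-3-{(2R,3S)-5-ethoxy-2,3-dimethyl-7-[(2-methylbut-3-en-2-yl)oxy]-8-[(2S)-5-methyl-2-(prop-1-en-2-yl)hex-4-en-1-yl]-4-oxo-3,4-dihydro-2H-chromen-6-yl}-3-phenylpropanoate | C=C(C)[C@@H](CC=C(C)C)Cc1c(OC(C)(C)C=C)c([C@@H](CC(=O)OC)c3ccccc3)c(OCC)c2c1O[C@H](C)[C@H](C)C2=O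
F3 | step 8 | (2S,3S)-3-hydroxy-2-methylbutanoic acid | C[C@H](O)[C@H](C)C(=O)O
F4 | step 8 | methyl (3S)-3-{2-ethoxy-4,6-dihydroxy-3-[(2S,3S)-3-hydroxy-2-methylbutanoyl]-5-[(2S)-5-methyl-2-(prop-1-en-2-yl)hex-4-en-1-yl]phenyl}-3-phenylpropanoate | COC(=O)C[C@@H](c1ccccc1)c1c(O)c(C[C@H](CC=C(C)C)C(C)=C)c(O)c(C(=O)[C@@H](C)[C@H](C)O)c1OCC
F5 | step 5 | 5-ethoxy-2-[(2S)-5-methyl-2-(prop-1-en-2-yl)hex-4-en-1-yl]-3-[(triisopropylsilyl)oxy]phenol | C=C(C)[C@@H](CC=C(C)C)Cc1c(O)cc(OCC)cc1O[Si](C(C)C)(C(C)C)C(C)C
F6 | step 5 | (4S)-5-ethoxy-8-[(2S)-5-methyl-2-(prop-1-en-2-yl)hex-4-en-1-yl]-4-phenyl-7-[(triisopropylsilyl)oxy]-3,4-dihydro-2H-chromen-2-ol, both anomers | C=C(C)[C@@H](CC=C(C)C)Cc1c2OC(O)C[C@@H](c3ccccc3)c2c(OCC)cc1O[Si](C(C)C)(C(C)C)C(C)C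
F7 | step 5 | (4S)-5-ethoxy-8-[(2S)-5-methyl-2-(prop-1-en-2-yl)hex-4-en-1-yl]-4-phenyl-7-[(triisopropylsilyl)oxy]-3,4-dihydro-2H-chromen-2-one | C=C(C)[C@@H](CC=C(C)C)Cc1c2OC(=O)C[C@@H](c3ccccc3)c2c(OCC)cc1O[Si](C(C)C)(C(C)C)C(C)C
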